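The readings are calculated for substances that don't exist, and the scatter is random.

At early times the substrate goes first: after 4.00 h the red run keeps 18.1% of it and shows 0.9% tris adduct, the green run 27.8% and 1.6%.

| flask | substrate | partner | remark | time |
|---|---|---|---|---|
| red | 0.013 M | 0.075 M | run made earlier |  |
| green | 0.052 M | 0.075 M | run made earlier |  |
| Friday's | 0.012 M | 0.0750 M |  | 4.0 d |
| Tuesday's | 0.025 M | 0.0750 M |  | 4.0 d |
| Saturday's | 0.050 M | 0.0750 M |  | 4.0 d |

| run | time / h | tris adduct / % | substrate / % |
|---|---|---|---|
| red | 4.00 | 0.9 | 18.1 |
| red | 8.00 | 3.8 | 3.7 |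
| red | 15.0 | 9.6 | 0.2 |
| red | 25.0 | 10.5 | 0 |
| red | 50.0 | 7.6 | 0 |
| green | 4.00 | 1.6 | 27.8 |
| green | 8.00 | 1.6 | 12.6 |
| green | 15.0 | 1.7 | 5.1 |
| green | 25.0 | 2.3 | 1.6 |
| green | 50.0 | 1.4 | 0.8 |

(scatter of a reading: 0.5 percentage points)

- "hardly changes" means that all values lie within two and a half points (for a concentration: within two and a half percent of the largest)

* [tris adduct] at the end for Friday's, Tuesday's, Saturday's, in this order
* the course of these numbers from the first flask to the last (falls all the way / rises, then falls / falls, then rises / rises all the way / hardly changes)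

The substrate is the reagent charged in the smaller amount, even in Saturday's flask, with 0.050 M against 0.0750 M of partner. That does not make it the limiting reagent for tris adduct, so I write the balance on both reagents, assuming 3 partner per tris adduct. On this count Saturday's substrate asks for 0.150 M of partner, more than the 0.0750 M charged, so in Saturday's flask the ceiling below comes from the partner. I assume that each substrate takes one partner early, and that what partner then stands must pay 2 further steps. Tuesday's flask thus offers 0.0250 M: the smaller of the substrate charged and the remaining partner divided by 2, which I call the tris ceiling C. Friday's has 0.0120 M and Saturday's 0.0125 M, so Tuesday's stands highest.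

Two runs now give the share of C that appears as tris adduct. At 25.0 h the red run, with C = 0.0130 M, reads 10.5%. The green run, with C = 0.0115 M, reads 10.4%. These come from opposite sides of the ceiling, so I trust the agreement.

The decline is where they part. Carried from 50.0 h to 4.0 d at the same fractional loss, the red run gives 4.19% and the green run 2.54%. The green one cheats: its fall is 0.9 percentage points against a scatter of 0.5 points, while the red fall is 2.9 points. I commit to the red share, which gives 5.03 × 10⁻⁴ M, 0.00105 M and 5.24 × 10⁻⁴ M.

The forecast reads 5.000 × 10⁻⁴ M, 9.000 × 10⁻⁴ M and 6.000 × 10⁻⁴ M, a course that rises, then falls, and expects “a modest maximum in the middle”. The flasks give 6.71 × 10⁻⁴ M, 0.00102 M and 5.26 × 10⁻⁴ M: rises, then falls.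

    partner + tris adduct → tetra adduct + by-product (k = 0.240 M⁻¹ h⁻¹)
    substrate + partner → single product + by-product (k = 6.40 M⁻¹ h⁻¹)
    tris adduct + by-product → side product (k = 0.540 M⁻¹ h⁻¹)
    partner + single product → bis adduct + by-product (k = 0.350 M⁻¹ h⁻¹)
    tris adduct ⇌ isomer of the product (K = 14.0, k = 0.120 h⁻¹)
    partner + bis adduct → tris adduct + by-product (k = 4.70 M⁻¹ h⁻¹)

Against the ceiling, Tuesday's flask ends at 4.08% of 0.0250 M and Saturday's at 4.21% of 0.0125 M, while Friday's ends higher, at 5.59% of 0.0120 M. In Saturday's flask, part of what keeps the tris adduct at 5.26 × 10⁻⁴ M is the falling back of the isomer of the product to tris adduct, acting together with the time given, which is short of ten times as long. Without that falling back Saturday's flask ends at 1.76 × 10⁻⁴ M, and with the time made ten times as long it stands at 7.77 × 10⁻⁵ M.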